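**Compound numbers used throughout:** 1 1-bromoicosane, 2 triphenylphosphine, 3 icosyltriphenylphosphonium bromide, 4 1H-pyrrole-2,5-dicarbaldehyde, 5 icosylidenetriphenylphosphorane, 6 sodium 2,5-diformylpyrrol-1-ide, 7 sodium 2-formyl-5-[(Z)-henicos-1-enyl]pyrrol-1-ide, 8 5-[(Z)-henicos-1-enyl]-1H-pyrrole-2-carbaldehyde, 9 5-henicosyl-1H-pyrrole-2-carbaldehyde (target).

## The problem

The target 9 is a 2,5-disubstituted 1H-pyrrole with a formyl group on C2, an unbranched henicosyl (C21) chain on C5, and C3, C4 and N1 unsubstituted. It has one aromatic ring, which need not be built if a suitable pyrrole can be bought, and no stereocentre. What must be controlled is therefore only the 2,5-placement of the two groups and the exact chain length. Attaching the chain is the real task: twenty-one sp3 carbons have to be joined to an α-position of an electron-rich heterocycle that polymerises in acid and is attacked by oxidants. The long chain also makes every intermediate waxy, so few steps and large polarity differences between product and by-products matter. Three groups limit the choice of reagents. The acidic N–H quenches carbanions. The formyl group, although a vinylogous formamide, still condenses with hydrazines and can be hydrogenolysed through its carbinol. The pyrrole π-system itself is sensitive. The feature that opens the structure is that C2 and C5 each carry exactly one exocyclic carbon, the formyl carbon on C2 and chain carbon C1' on C5. If C1' is raised to the aldehyde oxidation level, the core becomes the symmetric dialdehyde 4 with two homotopic formyl groups, and the chain can be joined between C1' and C2' by a carbonyl olefination. The one selectivity left is mono- against bis-reaction of two equal groups.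

## Retrosynthesis

**From 9 back to 8.** No skeletal bond is cut; the C1'–C2' single bond of 9 is traced back to a C1'=C2' double bond in the alkenyl aldehyde 8. This costs one reduction but turns the ring-to-chain junction into an olefination site. The forward step must saturate a 1,2-disubstituted, pyrrole-conjugated alkene and leave the formyl group alone. Mild heterogeneous hydrogenation is chosen, because α-formylpyrroles are slow to reduce under neutral conditions at atmospheric pressure. Diimide generated from an arenesulfonyl hydrazide was ruled out, since the hydrazide would condense with the formyl group of 8 to a sulfonylhydrazone under the warm conditions it needs. The alkene geometry of 8 is irrelevant because it is erased here.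

**From 8 back to 4 and 5.** The C1'=C2' double bond is cut, giving the symmetric dialdehyde 4 (which supplies C1' as one of its formyl carbons) and the C20 ylide 5. Two neighbouring cuts were weighed against this one:
- A cut of the ring–chain bond C5–C1' would need electrophilic substitution or metalation on a formylpyrrole. The formyl group then directs an incoming electrophile largely to C4, and metalation needs both N-protection and masking of the aldehyde.
- A cut of the ring–formyl bond would need a late Vilsmeier–Haack formylation of an α-alkylpyrrole. That is reliable in itself, but the alkylpyrrole must first be made by the same olefination and reduction, so the route is a step longer and passes through an acid-sensitive, unstabilised alkylpyrrole.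

With 4, the 2,5-pattern and the correct oxidation state of the surviving formyl group are present from the start. The precursors are a six-carbon heterocycle and a straight-chain ylide. The forward reaction must deal with the N–H and stop after one olefination. Both are handled by running the reaction on the N-sodio salt 6, which leads to 8 through its salt 7. Deprotonation protects the ylide from the N–H. It also makes the remaining formyl group of 7 a poorer electrophile than either formyl group of 6.

**From 5 back to 3, and from 3 back to 1 and 2.** The ylide 5 is the conjugate base of the phosphonium salt 3, generated in the flask with a non-nucleophilic sodium amide base. The P–C bond of 3 is cut to the primary bromide 1 and the phosphine 2, both bulk chemicals; the forward step is a simple quaternisation.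

## Roads not taken

**Alternative 1: ring-closing metathesis at C3–C4, then aromatisation.**
- Cut: the C3=C4 bond of the ring.
- Forward key step: the bis-allylic secondary amine A1, methyl 2-(tetracos-1-en-3-ylamino)but-3-enoate, handled as its p-toluenesulfonate salt, would be closed with second-generation Grubbs catalyst (H2IMes)(PCy3)Cl2Ru=CHPh to the 3-pyrroline A2, methyl 5-henicosyl-2,5-dihydro-1H-pyrrole-2-carboxylate. Dehydrogenation would then give the pyrrole ester A3, methyl 5-henicosyl-1H-pyrrole-2-carboxylate, and a reduction/oxidation pair would adjust the ester to the aldehyde.
- Merits: five-membered ring closure by metathesis is dependable, every step gives a single constitutional product, and there is no mono/bis statistics.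
- Weak points: A1 is a secondary amine flanked by two branched allylic carbons, one of them a vinylglycine ester that readily isomerises into conjugation. It needs several steps to assemble and must be protonated to keep the ruthenium carbene alive. After ring closure three further redox operations are needed.
- Comparison: this road is better in that no step depends on differentiating two equal groups. The chosen plan sets against that a bought ring, a formyl group already at the right oxidation level, and roughly a third of the step count.

**Alternative 2: dienyl azide cyclisation forming N1–C5.**
- Cut: the N1–C5 bond.
- Forward key step: the azide A4, ethyl (2Z,4E)-2-azidohexacosa-2,4-dienoate, would lose dinitrogen under Rh2(O2CC3F7)4 catalysis and close to the pyrrole ester A5, ethyl 5-henicosyl-1H-pyrrole-2-carboxylate.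
- Merits: the 2,5-pattern is written into the open-chain precursor, the closure is catalytic and mild, and it gives no regioisomers and no statistical mixture.
- Weak points: A4 must come from a condensation of an azidoacetate ester with a long-chain enal that is not a stock chemical and has γ-hydrogens open to deprotonation. A lipophilic vinyl azide has to be handled. The product A5 is again an ester that needs two redox steps to become the aldehyde.
- Comparison: in selectivity this road is at least as good as the chosen one and arguably better. The chosen plan has to set against it its brevity, the absence of azide chemistry, and a rate difference between the first and second olefination that rests on charge localisation in 7.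

**Alternative 3: azomethine ylide cycloaddition with an acetylene equivalent.**
- Cut: the C2–C3 and C4–C5 bonds.
- Forward key step: the glycine imine A6, methyl N-docosylideneglycinate, would be metalated with AgOAc and an amine base and added to the bis-sulfone A7, (E)-1,2-bis(phenylsulfonyl)ethene, to give the pyrrolidine A8, methyl 5-henicosyl-3,4-bis(phenylsulfonyl)pyrrolidine-2-carboxylate. Twofold base-induced elimination of the sulfonyl groups would lead to the pyrrole ester A3 without an oxidant.
- Merits: it is convergent, builds the ring and places both α-substituents in one step, and would be the better choice if 3,4-substituted analogues were wanted.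
- Weak points: A6 is an enolisable aliphatic aldimine that tautomerises and self-condenses. Four stereocentres are created only to be destroyed. Two phenylsulfonyl groups are carried as waste. The ester still has to be adjusted to the aldehyde.
- Comparison: for the bare 2,5-pattern this road constructs what can be purchased. The chosen plan is shorter and more atom-economical; its own weak point, the desymmetrisation of 4, is addressed by stoichiometry and by the deactivation of 7.

Key step: step 2

Assumption: 1H-pyrrole-2,5-dicarbaldehyde 4 is taken as a purchasable building block. The olefination product 8 is drawn as the Z isomer expected from a lithium-free unstabilised ylide; any E isomer formed alongside converges on 9 in step 3.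

## Route

Step 1
Reactants: 1 1-bromoicosane; 2 triphenylphosphine
Product: 3 icosyltriphenylphosphonium bromide
Conditions: neat melt, 130 °C, N2, 16 h; trituration with Et2O, drying under vacuum
Reagents that add atoms: none
Why: SN2 quaternisation of a triarylphosphine by an unhindered primary alkyl bromide (phosphonium salt formation); the melt keeps the waxy bromide homogeneous, and the salt is freed from neutral residues by trituration and dried thoroughly so that no water reaches the ylide.

Step 2
Reactants: 3 icosyltriphenylphosphonium bromide; 4 1H-pyrrole-2,5-dicarbaldehyde
Product: 8 5-[(Z)-henicos-1-enyl]-1H-pyrrole-2-carbaldehyde, via icosylidenetriphenylphosphorane 5 (not isolated), via sodium 2,5-diformylpyrrol-1-ide 6 (not isolated), via sodium 2-formyl-5-[(Z)-henicos-1-enyl]pyrrol-1-ide 7 (not isolated)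
Conditions: 3, NaN(SiMe3)2 (1.0 equiv), THF, 0 °C (forms 5); separately 4 (1.3 equiv), NaH (1.3 equiv), THF, 0 °C (forms 6); 5 added slowly to 6, 0 °C to 50 °C; aq NH4Cl
Reagents that add atoms: none
Why: Wittig olefination: NaN(SiMe3)2 converts 3 into the unstabilised ylide 5, and 4 is turned into its N-sodio salt 6 with NaH beforehand, so that the acidic N–H cannot protonate the ylide and no amide base meets a free formyl group. Ylide 5 adds to one formyl carbon of 6 to give an oxaphosphetane, which fragments by syn-cycloreversion into Ph3P=O and the C1'=C2' double bond of 7; no ring is closed and no stereocentre is formed. The closest known reaction type is the olefination of N-sodio pyrrole-2-carbaldehydes with alkylidenephosphoranes, together with the mono-olefination of symmetric aromatic dialdehydes. The selectivity needed is mono- over bis-olefination: in 6 the pyrrolide charge is shared between two formyl groups, whereas in 7 it rests on the single remaining one, which becomes a vinylogous formamidate and a poorer electrophile, and the ylide is the limiting reagent added slowly to an excess of 6. Site selectivity is not an issue because the two formyl groups of 4 are homotopic. The lithium-free ylide should give mainly the Z-alkene, but either geometry serves since step 3 removes the double bond. Aqueous NH4Cl reprotonates 7 to 8, and the polar excess of 4 and the Ph3P=O should separate cleanly from the lipophilic product on silica.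

Step 3
Reactants: 8 5-[(Z)-henicos-1-enyl]-1H-pyrrole-2-carbaldehyde
Product: 9 5-henicosyl-1H-pyrrole-2-carbaldehyde
Conditions: H2 (1 atm), 10% Pd/C, EtOAc/THF, rt; stopped after uptake of one equivalent of H2
Reagents that add atoms: none
Why: Heterogeneous catalytic hydrogenation of a 1,2-disubstituted alkene; the formyl group of a pyrrole-2-carbaldehyde is a vinylogous formamide and is reduced only slowly over Pd/C under neutral conditions at atmospheric pressure, as in the routine hydrogenolysis of benzyl esters of α-formylpyrroles, so the alkene should be saturated first.

## Compound list

1 | 1-bromoicosane | CCCCCCCCCCCCCCCCCCCCBr | starting material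
2 | triphenylphosphine | c1ccc(P(c2ccccc2)c2ccccc2)cc1 | starting material
3 | icosyltriphenylphosphonium bromide | CCCCCCCCCCCCCCCCCCCC[P+](c1ccccc1)(c1ccccc1)c1ccccc1.[Br-] | intermediate
4 | 1H-pyrrole-2,5-dicarbaldehyde | O=Cc1ccc(C=O)[nH]1 | starting material
5 | icosylidenetriphenylphosphorane | CCCCCCCCCCCCCCCCCCCC=P(c1ccccc1)(c1ccccc1)c1ccccc1 | intermediate (not isolated)
6 | sodium 2,5-diformylpyrrol-1-ide | O=Cc1ccc(C=O)[n-]1.[Na+] | intermediate (not isolated)
7 | sodium 2-formyl-5-[(Z)-henicos-1-enyl]pyrrol-1-ide | CCCCCCCCCCCCCCCCCCC/C=C\c1ccc(C=O)[n-]1.[Na+] | intermediate (not isolated)
8 | 5-[(Z)-henicos-1-enyl]-1H-pyrrole-2-carbaldehyde | CCCCCCCCCCCCCCCCCCC/C=C\c1ccc(C=O)[nH]1 | intermediate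
9 | 5-henicosyl-1H-pyrrole-2-carbaldehyde | CCCCCCCCCCCCCCCCCCCCCc1ccc(C=O)[nH]1 | target

## Step count and risks

Total step count: 3. Longest linear sequence: 3 steps (1 → 3 → 8 → 9).

**Step 2 (key step).** Two things are most likely to go wrong. The first is incomplete olefination, because the N-sodio salt 6 may aggregate or stay undissolved in THF and its formyl groups are deactivated by the pyrrolide charge. The second is over-olefination of the second formyl group wherever the ylide is locally in excess. Fallback: the N–H is removed by protection instead of deprotonation. Setting out from 4, treatment with di-tert-butyl dicarbonate and catalytic 4-dimethylaminopyridine in MeCN should give tert-butyl 2,5-diformyl-1H-pyrrole-1-carboxylate F1, a neutral, soluble and more electrophilic dialdehyde. Slow addition of one equivalent of ylide 5 (from 3 as in step 2) to F1 in THF at −78 °C should give tert-butyl 2-formyl-5-[(Z)-henicos-1-enyl]-1H-pyrrole-1-carboxylate F2. Methanolysis of the activated carbamate with K2CO3 in MeOH at room temperature returns to the route at 8.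

**Step 3.** The likely failure is over-reduction of the formyl group (hydrogenation to the carbinol followed by hydrogenolysis) once the alkene is consumed, or sluggish uptake caused by traces of phosphorus compounds on the catalyst. Fallback: the metal is abandoned in favour of concerted hydrogen transfer from diimide, generated from dipotassium azodicarboxylate KO2C–N=N–CO2K and acetic acid in THF/MeOH at room temperature. Diimide does not reduce polarised C=O bonds, and this source contains no hydrazide that could condense with the aldehyde. The fallback sets out from 8 and arrives directly at 9 (F0, no new compound).

**Step 1.** The likely failure is incomplete quaternisation, since displacement by the bulky phosphine on a long, waxy primary bromide is slow. Unreacted 1 and 2 are hard to remove from an equally waxy salt, and a wet or impure salt spoils the ylide titre. Fallback: the electrophile is changed. Setting out from 1, a Finkelstein exchange with NaI in refluxing acetone should give 1-iodoicosane F3. This reacts with 2 in refluxing MeCN to icosyltriphenylphosphonium iodide F4, which is expected to crystallise more readily. Deprotonation of F4 with NaN(SiMe3)2 in THF returns to the route at the ylide 5.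

## Further compounds

F1 | step 2 | tert-butyl 2,5-diformyl-1H-pyrrole-1-carboxylate | CC(C)(C)OC(=O)n1c(C=O)ccc1C=O
F2 | step 2 | tert-butyl 2-formyl-5-[(Z)-henicos-1-enyl]-1H-pyrrole-1-carboxylate | CCCCCCCCCCCCCCCCCCC/C=C\c1ccc(C=O)n1C(=O)OC(C)(C)C
F0 | step 3 | none | none
F3 | step 1 | 1-iodoicosane | CCCCCCCCCCCCCCCCCCCCI
F4 | step 1 | icosyltriphenylphosphonium iodide | CCCCCCCCCCCCCCCCCCCC[P+](c1ccccc1)(c1ccccc1)c1ccccc1.[I-]
A1 | alternative 1 | methyl 2-(tetracos-1-en-3-ylamino)but-3-enoate (diastereomer mixture, handled as its p-toluenesulfonate salt) | C=CC(NC(C=C)CCCCCCCCCCCCCCCCCCCCC)C(=O)OC
A2 | alternative 1 | methyl 5-henicosyl-2,5-dihydro-1H-pyrrole-2-carboxylate (diastereomer mixture) | COC(=O)C1C=CC(CCCCCCCCCCCCCCCCCCCCC)N1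
A3 | alternative 1 | methyl 5-henicosyl-1H-pyrrole-2-carboxylate | CCCCCCCCCCCCCCCCCCCCCc1ccc(C(=O)OC)[nH]1
A4 | alternative 2 | ethyl (2Z,4E)-2-azidohexacosa-2,4-dienoate | CCCCCCCCCCCCCCCCCCCCC/C=C/C=C(\N=[N+]=[N-])C(=O)OCC
A5 | alternative 2 | ethyl 5-henicosyl-1H-pyrrole-2-carboxylate | CCCCCCCCCCCCCCCCCCCCCc1ccc(C(=O)OCC)[nH]1
A6 | alternative 3 | methyl N-docosylideneglycinate | CCCCCCCCCCCCCCCCCCCCCC=NCC(=O)OC
A7 | alternative 3 | (E)-1,2-bis(phenylsulfonyl)ethene | O=S(=O)(/C=C/S(=O)(=O)c1ccccc1)c1ccccc1
A8 | alternative 3 | methyl 5-henicosyl-3,4-bis(phenylsulfonyl)pyrrolidine-2-carboxylate (racemic, 2,5-cis, 3,4-trans) | COC(=O)[C@H]1N[C@@H](CCCCCCCCCCCCCCCCCCCCC)[C@@H](S(=O)(=O)c2ccccc2)[C@@H]1S(=O)(=O)c1ccccc1
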